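**Retrosynthetic overview**
- Last bonds: the free acid is released from its methyl ester by an esterase at neutral pH, after the cis-diol acetonide is opened with aqueous acetic acid.
- Key disconnection: the enamide N–C(ring) bond, made by copper-catalysed N-vinylation of a primary enamide (fragment B) with an α-iodoenone (fragment A).
- Fragment A: α-iodination of a cis-diol enone, which comes from a catalytic enantioselective desymmetrising oxa-Michael addition on an achiral p-quinol, itself made from a phenol by Sonogashira coupling, hydrogenation and dearomatisation.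
- Fragment B: Wittig olefination of an α-methyl aldehyde; the syn-dimethyl array comes from lipase desymmetrisation of a meso diol, and the isobutyl end from a copper-catalysed Grignard coupling.
- Rings: the six-membered carbocycle is the dearomatised phenol ring and is never constructed. The only rings formed are, in order, a transient cis-fused dioxaborolane (step 4) and the dioxolane acetonide (step 5), which is opened in step 16.

Assumption: the quinidine-derived thiourea is taken to give the (1R,6S) cis-diol in step 4; if the sense of induction proves opposite, the quinine-derived pseudoenantiomer is used in the same step.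

The target is read as the cis-(4R,5S)-diol of the cyclohexenone carrying the (2E,4S,6S)-4,6,8-trimethylnon-2-enoyl amide (syn-dimethyl).

**Fragment A (steps 1–6)**

Step 1
Reactants: 1 4-iodophenol; 2 methyl pent-4-ynoate
Product: 3 methyl 5-(4-hydroxyphenyl)pent-4-ynoate
Conditions: PdCl2(PPh3)2 (2 mol%), CuI (4 mol%), Et3N, THF, rt
Reagents that add atoms: none
Why: Sonogashira coupling, in which oxidative addition of the aryl iodide to zerovalent palladium and transmetalation from the copper acetylide run at room temperature and tolerate the free phenol and the ester.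

Step 2
Reactants: 3 methyl 5-(4-hydroxyphenyl)pent-4-ynoate
Product: 4 methyl 5-(4-hydroxyphenyl)pentanoate
Conditions: H2 (1 atm), 10% Pd/C, EtOAc/MeOH, rt
Reagents that add atoms: none
Why: Heterogeneous catalytic hydrogenation saturates the alkyne fully and leaves the arene, phenol and ester untouched.

Step 3
Reactants: 4 methyl 5-(4-hydroxyphenyl)pentanoate
Product: 6 methyl 5-(1-hydroxy-4-oxocyclohexa-2,5-dien-1-yl)pentanoate, via peroxyquinol 5 (not isolated)
Conditions: Oxone (2KHSO5·KHSO4·K2SO4), NaHCO3, MeCN/H2O, rt; then aq. Na2S2O3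
Reagents that add atoms: potassium peroxymonosulfate, [K+].[O-]S(=O)(=O)OO
Why: Oxidative dearomatisation, in which singlet oxygen generated from peroxymonosulfate adds para to the phenol to give the p-peroxyquinol and thiosulfate reduces the hydroperoxide to the achiral, prochiral p-quinol.

Step 4
Reactants: 6 methyl 5-(1-hydroxy-4-oxocyclohexa-2,5-dien-1-yl)pentanoate
Product: 8 methyl 5-[(1R,6S)-1,6-dihydroxy-4-oxocyclohex-2-en-1-yl]pentanoate, via phenylboronate 7 (not isolated)
Conditions: PhB(OH)2 (1.5 equiv), N-[3,5-bis(trifluoromethyl)phenyl]-N'-(9-deoxy-epi-quinidin-9-yl)thiourea (20 mol%), 4 Å molecular sieves, toluene, rt to 40 °C; then pinacol, rt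
Reagents that add atoms: phenylboronic acid, OB(O)c1ccccc1
Why: Boronate-tethered organocatalytic intramolecular oxa-Michael desymmetrisation, in which the boronic hemiester of the tertiary hydroxyl delivers its B–OH only to the cis face while the bifunctional amine–thiourea selects one of the two enantiotopic enone arms, setting the quaternary C1 (R) and C6 (S) together as the cis-diol.

Step 5
Reactants: 8 methyl 5-[(1R,6S)-1,6-dihydroxy-4-oxocyclohex-2-en-1-yl]pentanoate
Product: 9 methyl 5-[(3aR,7aS)-2,2-dimethyl-6-oxo-7,7a-dihydro-1,3-benzodioxol-3a(6H)-yl]pentanoate (the acetonide of 8)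
Conditions: 2,2-dimethoxypropane, PPTS (cat.), acetone, rt
Reagents that add atoms: 2,2-dimethoxypropane, COC(C)(C)OC
Why: Acid-catalysed transacetalisation closes the five-membered isopropylidene acetal on the cis-1,2-diol without touching either stereocentre.

Step 6
Reactants: 9 methyl 5-[(3aR,7aS)-2,2-dimethyl-6-oxo-7,7a-dihydro-1,3-benzodioxol-3a(6H)-yl]pentanoate
Product: 10 methyl 5-[(3aR,7aS)-5-iodo-2,2-dimethyl-6-oxo-7,7a-dihydro-1,3-benzodioxol-3a(6H)-yl]pentanoate
Conditions: I2, pyridine, CH2Cl2, 0 °C to rt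
Reagents that add atoms: iodine, II
Why: Johnson α-iodination (Baylis–Hillman-type conjugate addition of pyridine, iodination of the enolate, elimination) puts iodine specifically on the enone α-carbon, as known for 4,5-acetonide-protected cyclohexenones.

**Fragment B (steps 7–14)**

Step 7
Reactants: 11 meso-2,4-dimethylglutaric anhydride, i.e. cis-(3R,5S)-3,5-dimethyloxane-2,6-dione
Product: 12 meso-(2R,4S)-2,4-dimethylpentane-1,5-diol
Conditions: LiAlH4, THF, 0 °C to reflux; Fieser work-up
Reagents that add atoms: none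
Why: Hydride reduction of the cyclic anhydride to the diol proceeds without epimerising the α-methyl carbons, so the meso relationship is kept.

Step 8
Reactants: 12 meso-(2R,4S)-2,4-dimethylpentane-1,5-diol
Product: 13 (2S,4R)-5-hydroxy-2,4-dimethylpentyl acetate, i.e. (2R,4S)-5-acetoxy-2,4-dimethylpentan-1-ol
Conditions: Pseudomonas fluorescens lipase (Amano lipase AK), vinyl acetate, THF, rt
Reagents that add atoms: vinyl acetate, C=COC(C)=O
Why: Lipase-catalysed enantiotopic-group-selective transesterification of a meso diol, in which the enzyme acylates only the hydroxymethyl on the (S)-configured carbon and vinyl alcohol tautomerises to acetaldehyde to make it irreversible, fixing the absolute configuration of both methyl-bearing carbons.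

Step 9
Reactants: 13 (2S,4R)-5-hydroxy-2,4-dimethylpentyl acetate
Product: 14 (2S,4R)-2,4-dimethyl-5-(tosyloxy)pentyl acetate
Conditions: TsCl, Et3N, DMAP (cat.), CH2Cl2, 0 °C to rt
Reagents that add atoms: p-toluenesulfonyl chloride, Cc1ccc(cc1)S(Cl)(=O)=O
Why: Sulfonylation of the free primary alcohol leaves the acetate and both stereocentres untouched.

Step 10
Reactants: 14 (2S,4R)-2,4-dimethyl-5-(tosyloxy)pentyl acetate; 15 isopropylmagnesium chloride
Product: 17 (2S,4S)-2,4,6-trimethylheptan-1-ol, via coupled acetate 16 (not isolated)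
Conditions: i-PrMgCl (3 equiv), Li2CuCl4 (5 mol%), THF, −78 to 0 °C; then K2CO3 (cat.), MeOH, rt
Reagents that add atoms: none
Why: Copper-catalysed Grignard cross-coupling with a primary tosylate (Kochi/Fouquet–Schlosser type) displaces at CH2 without touching the neighbouring stereocentre, and the methanolysis then delivers the same alcohol even if the Grignard has partly cleaved the acetate.

Step 11
Reactants: 17 (2S,4S)-2,4,6-trimethylheptan-1-ol
Product: 18 (2S,4S)-2,4,6-trimethylheptanal
Conditions: TEMPO (10 mol%), PhI(OAc)2 (1.1 equiv), CH2Cl2, rt; used directly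
Reagents that add atoms: none
Why: Oxoammonium (TEMPO) oxidation stops at the aldehyde under non-basic conditions, so the α-methyl stereocentre is not epimerised.

Step 12
Reactants: 18 (2S,4S)-2,4,6-trimethylheptanal; 19 methyl (triphenylphosphoranylidene)acetate
Product: 20 methyl (2E,4S,6S)-4,6,8-trimethylnon-2-enoate
Conditions: CH2Cl2, rt to 40 °C
Reagents that add atoms: none
Why: Wittig olefination with a stabilised ylide gives the (E)-enoate under neutral conditions that preserve the α-stereocentre.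

Step 13
Reactants: 20 methyl (2E,4S,6S)-4,6,8-trimethylnon-2-enoate
Product: 21 (2E,4S,6S)-4,6,8-trimethylnon-2-enoic acid
Conditions: LiOH, THF/MeOH/H2O, rt; then 1 M HCl
Reagents that add atoms: lithium hydroxide, [Li+].[OH-]
Why: Saponification of the unhindered methyl ester is fast at room temperature, where the γ-stereocentre and the (E)-alkene are stable.

Step 14
Reactants: 21 (2E,4S,6S)-4,6,8-trimethylnon-2-enoic acid
Product: 23 (2E,4S,6S)-4,6,8-trimethylnon-2-enamide, via acyl imidazole 22 (not isolated)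
Conditions: 1,1'-carbonyldiimidazole, THF, rt; then aq. NH3, 0 °C to rt
Reagents that add atoms: ammonia, N; 1,1'-carbonyldiimidazole, O=C(n1ccnc1)n1ccnc1 (imidazolyl of 22 only)
Why: Acyl imidazole activation followed by aminolysis gives the primary amide, acyl substitution being much faster than conjugate addition to the γ-branched enoyl unit.

**Union and endgame (steps 15–17)**

Step 15
Reactants: 10 methyl 5-[(3aR,7aS)-5-iodo-2,2-dimethyl-6-oxo-7,7a-dihydro-1,3-benzodioxol-3a(6H)-yl]pentanoate; 23 (2E,4S,6S)-4,6,8-trimethylnon-2-enamide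
Product: 24 methyl 5-[(3aR,7aS)-2,2-dimethyl-6-oxo-5-{[(2E,4S,6S)-4,6,8-trimethylnon-2-enoyl]amino}-7,7a-dihydro-1,3-benzodioxol-3a(6H)-yl]pentanoate
Conditions: CuI (10 mol%), N,N'-dimethylethylenediamine (20 mol%), Cs2CO3 (1.5 equiv), THF, 60 °C
Reagents that add atoms: none
Why: Copper-catalysed Goldberg-type N-vinylation (Buchwald amidation of a vinyl iodide) joins the amide nitrogen to the iodide-bearing carbon with the double bond kept in place, and carbonate in THF is mild enough for the ester, the acetonide and the β-alkoxy ketone.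

Step 16
Reactants: 24 methyl 5-[(3aR,7aS)-2,2-dimethyl-6-oxo-5-{[(2E,4S,6S)-4,6,8-trimethylnon-2-enoyl]amino}-7,7a-dihydro-1,3-benzodioxol-3a(6H)-yl]pentanoate
Product: 25 methyl 5-[(1R,6S)-1,6-dihydroxy-4-oxo-3-{[(2E,4S,6S)-4,6,8-trimethylnon-2-enoyl]amino}cyclohex-2-en-1-yl]pentanoate
Conditions: AcOH/H2O (4:1), 40 °C
Reagents that add atoms: none
Why: Acid-catalysed acetal hydrolysis with aqueous acetic acid opens the isopropylidene acetal but is too weak to ionise the tertiary allylic alcohol or dehydrate the β-hydroxy ketone.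

Step 17
Reactants: 25 methyl 5-[(1R,6S)-1,6-dihydroxy-4-oxo-3-{[(2E,4S,6S)-4,6,8-trimethylnon-2-enoyl]amino}cyclohex-2-en-1-yl]pentanoate
Product: 26 Salternamide E, 5-[(1R,6S)-1,6-dihydroxy-4-oxo-3-{[(2E,4S,6S)-4,6,8-trimethylnon-2-enoyl]amino}cyclohex-2-en-1-yl]pentanoic acid
Conditions: pig liver esterase (a carboxylesterase), 0.1 M phosphate buffer pH 7.4, 10% DMSO, 30 °C; then acidify to pH 4, extract with EtOAc
Reagents that add atoms: water, O
Why: Esterase-catalysed hydrolysis at neutral pH cleaves the methyl ester without the base that would cause retro-oxa-Michael reaction, dehydration or aromatisation of the β-hydroxy enone, and it touches neither amide nor stereocentre.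

**Compound list**

1 | 4-iodophenol | Oc1ccc(I)cc1 | starting material
2 | methyl pent-4-ynoate | COC(=O)CCC#C | starting material
3 | methyl 5-(4-hydroxyphenyl)pent-4-ynoate | COC(=O)CCC#Cc1ccc(O)cc1 | intermediate
4 | methyl 5-(4-hydroxyphenyl)pentanoate | COC(=O)CCCCc1ccc(O)cc1 | intermediate
5 | methyl 5-(1-hydroperoxy-4-oxocyclohexa-2,5-dien-1-yl)pentanoate (peroxyquinol) | COC(=O)CCCCC1(OO)C=CC(=O)C=C1 | intermediate
6 | methyl 5-(1-hydroxy-4-oxocyclohexa-2,5-dien-1-yl)pentanoate (p-quinol) | COC(=O)CCCCC1(O)C=CC(=O)C=C1 | intermediate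
7 | methyl 5-[(3aR,7aS)-6-oxo-2-phenyl-7,7a-dihydro-1,3,2-benzodioxaborol-3a(6H)-yl]pentanoate (cyclic phenylboronate of 8) | O=C1C=C[C@@]2(CCCCC(=O)OC)OB(c3ccccc3)O[C@H]2C1 | intermediate
8 | methyl 5-[(1R,6S)-1,6-dihydroxy-4-oxocyclohex-2-en-1-yl]pentanoate | O=C1C=C[C@](O)(CCCCC(=O)OC)[C@@H](O)C1 | intermediate
9 | methyl 5-[(3aR,7aS)-2,2-dimethyl-6-oxo-7,7a-dihydro-1,3-benzodioxol-3a(6H)-yl]pentanoate | O=C1C=C[C@@]2(CCCCC(=O)OC)OC(C)(C)O[C@H]2C1 | intermediate
10 | methyl 5-[(3aR,7aS)-5-iodo-2,2-dimethyl-6-oxo-7,7a-dihydro-1,3-benzodioxol-3a(6H)-yl]pentanoate | O=C1C(I)=C[C@@]2(CCCCC(=O)OC)OC(C)(C)O[C@H]2C1 | intermediate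
11 | meso-2,4-dimethylglutaric anhydride, cis-(3R,5S)-3,5-dimethyloxane-2,6-dione | O=C1[C@H](C)C[C@H](C)C(=O)O1 | starting material
12 | meso-(2R,4S)-2,4-dimethylpentane-1,5-diol | OC[C@H](C)C[C@H](C)CO | intermediate
13 | (2S,4R)-5-hydroxy-2,4-dimethylpentyl acetate | OC[C@H](C)C[C@H](C)COC(C)=O | intermediate
14 | (2S,4R)-2,4-dimethyl-5-(tosyloxy)pentyl acetate | Cc1ccc(cc1)S(=O)(=O)OC[C@H](C)C[C@H](C)COC(C)=O | intermediate
15 | isopropylmagnesium chloride | CC(C)[Mg]Cl | starting material
16 | (2S,4S)-2,4,6-trimethylheptyl acetate | CC(C)C[C@H](C)C[C@H](C)COC(C)=O | intermediate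
17 | (2S,4S)-2,4,6-trimethylheptan-1-ol | CC(C)C[C@H](C)C[C@H](C)CO | intermediate
18 | (2S,4S)-2,4,6-trimethylheptanal | CC(C)C[C@H](C)C[C@H](C)C=O | intermediate
19 | methyl (triphenylphosphoranylidene)acetate | COC(=O)C=P(c1ccccc1)(c1ccccc1)c1ccccc1 | starting material
20 | methyl (2E,4S,6S)-4,6,8-trimethylnon-2-enoate | CC(C)C[C@H](C)C[C@H](C)/C=C/C(=O)OC | intermediate
21 | (2E,4S,6S)-4,6,8-trimethylnon-2-enoic acid | CC(C)C[C@H](C)C[C@H](C)/C=C/C(=O)O | intermediate
22 | (2E,4S,6S)-1-(imidazol-1-yl)-4,6,8-trimethylnon-2-en-1-one (acyl imidazole) | CC(C)C[C@H](C)C[C@H](C)/C=C/C(=O)n1ccnc1 | intermediate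
23 | (2E,4S,6S)-4,6,8-trimethylnon-2-enamide | CC(C)C[C@H](C)C[C@H](C)/C=C/C(N)=O | intermediate
24 | methyl 5-[(3aR,7aS)-2,2-dimethyl-6-oxo-5-{[(2E,4S,6S)-4,6,8-trimethylnon-2-enoyl]amino}-7,7a-dihydro-1,3-benzodioxol-3a(6H)-yl]pentanoate | CC(C)C[C@H](C)C[C@H](C)/C=C/C(=O)NC1=C[C@@]2(CCCCC(=O)OC)OC(C)(C)O[C@H]2CC1=O | intermediate
25 | methyl 5-[(1R,6S)-1,6-dihydroxy-4-oxo-3-{[(2E,4S,6S)-4,6,8-trimethylnon-2-enoyl]amino}cyclohex-2-en-1-yl]pentanoate | CC(C)C[C@H](C)C[C@H](C)/C=C/C(=O)NC1=C[C@](O)(CCCCC(=O)OC)[C@@H](O)CC1=O | intermediate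
26 | Salternamide E | CC(C)C[C@H](C)C[C@H](C)/C=C/C(=O)NC1=C[C@](O)(CCCCC(=O)O)[C@@H](O)CC1=O | target

**Step count and risk**

Total step count: 17. Longest linear sequence: 11 steps (11 → 12 → 13 → 14 → 17 → 18 → 20 → 21 → 23 → 24 → 25 → 26); the fragment A branch is 9 steps from 1.

The three steps most likely to fail:

Step 4 (enantioselectivity and rate of the boronate oxa-Michael on a 4-alkyl p-quinol). The fallback sets out from 6 and comes back at 8. It replaces the boron tether and thiourea by a hemiacetal tether and chiral Brønsted acid catalysis. Compound 6 is stirred with 2-methylpropanal and a BINOL-derived chiral phosphoric acid (TRIP, 5–10 mol%, enantiomer chosen by screening) in CH2Cl2 over molecular sieves. The hemiacetal formed at the tertiary hydroxyl then adds in an enantiodetermining oxa-Michael step to give the cis-fused dioxolane methyl 5-[(2R,3aR,7aS)-2-isopropyl-6-oxo-7,7a-dihydro-1,3-benzodioxol-3a(6H)-yl]pentanoate F1. Hydrolysis of this acetal with aqueous TFA in THF at 0 °C gives diol 8.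

Step 15 (the carbonate base may trigger retro-oxa-Michael elimination of the β-alkoxy ketone, or the hindered α-iodoenone may couple sluggishly). The fallback sets out from 10 and comes back at 24. It introduces nitrogen as azide under near-neutral conditions and attaches the acyl group afterwards. Compound 10 is treated with NaN3, CuI (10 mol%), sodium ascorbate and N,N'-dimethylethylenediamine in EtOH/H2O at rt to give the vinyl azide methyl 5-[(3aR,7aS)-5-azido-2,2-dimethyl-6-oxo-7,7a-dihydro-1,3-benzodioxol-3a(6H)-yl]pentanoate F2. Staudinger reduction (PMe3, THF, then H2O) gives the 2-aminoenone methyl 5-[(3aR,7aS)-5-amino-2,2-dimethyl-6-oxo-7,7a-dihydro-1,3-benzodioxol-3a(6H)-yl]pentanoate F3. This is acylated in CH2Cl2/pyridine at −20 °C with (2E,4S,6S)-4,6,8-trimethylnon-2-enoyl chloride F4, made from acid 21 with oxalyl chloride and catalytic DMF, to give 24.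

Step 16 (acid may ionise the tertiary allylic alcohol or dehydrate the β-hydroxy ketone towards a phenol). The fallback sets out from 8 and comes back at 25. It swaps the acid-labile acetonide for silyl ethers removed by fluoride. Compound 8 is silylated with Et3SiOTf and 2,6-lutidine in CH2Cl2 at −78 to 0 °C to give methyl 5-[(1R,6S)-4-oxo-1,6-bis(triethylsilyloxy)cyclohex-2-en-1-yl]pentanoate F5. Iodination with I2 and pyridine gives methyl 5-[(1R,6S)-3-iodo-4-oxo-1,6-bis(triethylsilyloxy)cyclohex-2-en-1-yl]pentanoate F6. Coupling with 23 under the CuI, N,N'-dimethylethylenediamine and Cs2CO3 conditions of step 15 gives methyl 5-[(1R,6S)-4-oxo-1,6-bis(triethylsilyloxy)-3-{[(2E,4S,6S)-4,6,8-trimethylnon-2-enoyl]amino}cyclohex-2-en-1-yl]pentanoate F7. HF·pyridine buffered with pyridine in THF at 0 °C then removes both silyl groups to give 25.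

**Further compounds**

F1 | step 4 | methyl 5-[(2R,3aR,7aS)-2-isopropyl-6-oxo-7,7a-dihydro-1,3-benzodioxol-3a(6H)-yl]pentanoate | O=C1C=C[C@@]2(CCCCC(=O)OC)O[C@H](C(C)C)O[C@H]2C1
F2 | step 15 | methyl 5-[(3aR,7aS)-5-azido-2,2-dimethyl-6-oxo-7,7a-dihydro-1,3-benzodioxol-3a(6H)-yl]pentanoate | O=C1C(N=[N+]=[N-])=C[C@@]2(CCCCC(=O)OC)OC(C)(C)O[C@H]2C1
F3 | step 15 | methyl 5-[(3aR,7aS)-5-amino-2,2-dimethyl-6-oxo-7,7a-dihydro-1,3-benzodioxol-3a(6H)-yl]pentanoate | O=C1C(N)=C[C@@]2(CCCCC(=O)OC)OC(C)(C)O[C@H]2C1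
F4 | step 15 | (2E,4S,6S)-4,6,8-trimethylnon-2-enoyl chloride | CC(C)C[C@H](C)C[C@H](C)/C=C/C(Cl)=O
F5 | step 16 | methyl 5-[(1R,6S)-4-oxo-1,6-bis(triethylsilyloxy)cyclohex-2-en-1-yl]pentanoate | O=C1C=C[C@](O[Si](CC)(CC)CC)(CCCCC(=O)OC)[C@@H](O[Si](CC)(CC)CC)C1
F6 | step 16 | methyl 5-[(1R,6S)-3-iodo-4-oxo-1,6-bis(triethylsilyloxy)cyclohex-2-en-1-yl]pentanoate | O=C1C(I)=C[C@](O[Si](CC)(CC)CC)(CCCCC(=O)OC)[C@@H](O[Si](CC)(CC)CC)C1
F7 | step 16 | methyl 5-[(1R,6S)-4-oxo-1,6-bis(triethylsilyloxy)-3-{[(2E,4S,6S)-4,6,8-trimethylnon-2-enoyl]amino}cyclohex-2-en-1-yl]pentanoate | CC(C)C[C@H](C)C[C@H](C)/C=C/C(=O)NC1=C[C@](O[Si](CC)(CC)CC)(CCCCC(=O)OC)[C@@H](O[Si](CC)(CC)CC)CC1=O
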